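## The problem

Atoms carry the numbers C1 to O34 in the order of the SMILES string of target 33. The molecule is two bicyclic halves joined only through the C7=C8–C9 bridge. The east half is a cis-fused decalin (ring C: C2–C7; ring D: C5, C6, C27, C30, C31, C32) with the secondary methyl C1 on C2, the quaternary carbon C27 directly on fusion carbon C6 and the tertiary carbinol C32 on fusion carbon C5. The west half is a cyclohexane (ring B: C10, C11, C21–C24) trans-fused through C11–C21 to a 2,2-dimethyloxepan-3-one (ring A: C11, C13, C14, C15, C17, O20, C21), with the tertiary carbinol C24 next to C10. The eight stereocentres form two clusters, C2/C5/C6/C32 and C10/C11/C21/C24, too far apart to control each other, so each half must be made as one enantiomer and the union must touch neither. Within the east half C5, C6 and C32 can be fixed together and then steer C2; within the west half the C11/C21 pair can steer C10 and C24. The exocyclic C7=C8 alkene must have C9 on the C2 side (trans to C6), and C7 is flanked by two tertiary carbons that become epimerisable once C7 is a carbonyl. The tertiary alcohols and the alkene do not tolerate strong acid, the alkene rules out late hydrogenation, and the C15 α-alkoxy ketone tolerates neither strong base nor electron-transfer reductants. The east half opens because C27=C30–C31(O)–C2–C7=C6 is the 1,5-diene of a 2-alkenylbicyclo[2.2.2]oct-5-en-2-ol once C31 is bonded to C2: a [3,3] shift then makes C6–C27, cuts the temporary C2–C31 bond and leaves ring D with C27 on C6 and the C32 carbinol on C5.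

## Retrosynthesis

**33 back to 31.** No skeletal bond is cut. The C15 ketone is carried as an alcohol and O26 as a silyl ether, so 33 comes from triol 32 by oxidation of its only secondary alcohol, and 32 from 31 by fluoride. The reason is that the union uses an alkyllithium, which an α-alkoxy ketone would not survive. The forward steps must be near neutral and leave the tertiary alcohols and the alkene alone.

**31 back to 21 and 28.** The C8–C9 single bond is cut, giving alkenyl bromide 21 and primary iodide 28, to be rejoined by sp2–sp3 cross-coupling through borinate 30. The neighbouring cut at C7=C8, a Wittig reaction with C8 supplied by the west half, would need an unstabilised β-branched ylide to attack a ketone flanked by two tertiary carbons and to set the geometry in the same step. Cutting one bond further out lets the geometry be settled on a small east fragment and makes the union stereoretentive. Each partner is about half of 31. The coupling must keep the E geometry of 21 and tolerate its free tertiary alcohol.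

**21 back to 16.** C8 is removed as a bromomethylene unit (20, then ketone 19), and the C7 carbonyl is traced through alcohol 18 to the C2=C7 alkene of octalin 16. This lets one event, borane on the open face of the cis-octalin, set C2, and lets the steric difference between C6 (bearing C27) and C2 set the alkene geometry. The O34 acetal is removed at the bromide stage (20 to 21), because a bromoalkene resists protonation and the final alkene would not. Oxidation and olefination must not epimerise C2 or C6.

**16 back to 13.** The C31 oxygen of 13, needed by the key step, is removed through alcohol 14 and xanthate 15 by radical deoxygenation. The one-step Wolff–Kishner reduction is rejected: a hydrazone anion next to the C32 acetal oxygen would expel it (Kishner eliminative reduction). The precursor 13 is the direct product of the key step. The radical step must not lose the β-oxygen or add to C7.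

**13 back to 10 (key disconnection).** C6–C27 is cut and C2–C31 reconnected, which turns cis-octalone 13 into bicyclo[2.2.2]octenol 10. Against polar or radical closures of ring D, this makes the congested C6–C27 bond intramolecularly and fixes the cis fusion and the C5/C6/C32 relation by the shape of the bicycle. The precursor 10 is a rigid bicycle available from a phenol. The forward shift needs the alkenyl group syn to the etheno bridge and a C32 protecting group that cannot migrate to the alkoxide.

**10 back to 7.** The C31–C30 bond is cut to ketone 8 and alkenyl Grignard 9. Acetal 8 goes back to racemic ketol 7, and the (−)-menthyloxymethyl group of 8 serves as protecting group and resolving handle at once. An enantioselective dearomatisation was the alternative; the free o-quinol it gives dimerises and would have to be cracked again, so resolution at no cost in steps is preferred. Forward, the organometal must add from the etheno face and the diastereomers must separate.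

**7 back to 1.** Ketol 7 comes from acetate 6, and 6 from disulfone 5 and its unsaturated precursor 4 by hydrogenation followed by reductive elimination. 4 is the Diels–Alder adduct of dienone 2 and bis-sulfone 3, and 2 comes from 2,6-dimethylphenol 1 by Wessely acetoxylation. The dienophile adds on the acetoxy face, which puts the C32 oxygen syn to the new bridge. Using 3 as an acetylene equivalent and saturating the diene-derived bridge makes the new bridge the etheno bridge the key step needs; a plain ethylene equivalent would give the C32 epimer. All skeletal atoms of the east half except C8 and the isobutenyl carbons come from 1 and 3.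

**28 back to 22.** Protection and iodination lead back to triol 26, and this to cyclic carbonate 25. In 25 the O20–C17, C10–C11 and C24–O26 bonds are cut at once to give diepoxide 24, made from farnesyl carbonate 23 and farnesol 22. Building the rings one at a time would require an ether between a neopentylic secondary and a tertiary carbon, or a 7-endo hydroxy-epoxide closure against the 6-exo mode. The cascade asks the inner epoxide oxygen, the C10=C24 alkene and the carbonate to act in that order.

## Roads not taken

**Alternative 1:** The cut is in the west half: O20–C17, C10–C11 and C24–O26 are unmade together, so the west bicycle, as γ-lactone A2 that also holds C8 and C9, goes back to diepoxy tert-butyl ester A1. Forward, BF3·OEt2 or Me3SiOTf opens the terminal epoxide of A1, O20 closes the oxepane on C17, the C10=C24 alkene closes the cyclohexane on C11 and the ester oxygen traps the C24 cation.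
- Merits: three rings and four stereocentres in one step, absolute configuration from catalytic epoxidation, and the C24 oxygen installed directly.
- Weak points: it addresses the half for which a short route already exists and leaves the east decalin open. Because A2 carries C8, the union must be a Wittig reaction at C7=C8 with C8 as the nucleophile. That costs about five functional-group steps from A2, including protection of O26 against tetrahydrofuran closure onto C8, and it must olefinate a hindered, doubly α-branched, epimerisable ketone such as 19 with control of geometry.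
- Comparison: for the west bicycle this cascade is as good as or better than anything stepwise, and the chosen plan concedes the point. Its steps 17 and 18 use a cascade of the same family, ended by a carbonate on C9 (24 to 25) so that C8 can come from the east side. Against Alternative 1 as the leading idea, the chosen plan sets a key step that solves the half with no short solution, and a cross-coupling union in place of a Wittig reaction on a hindered ketone.

**Alternative 2:** The cut is C27–C30 of ring D: decalone A4 goes back to cyclohexane A3, which carries isopropenyl on C6 and acryloyl on C5. Forward, Fe(acac)3 and PhSiH3 transfer a hydrogen atom to the isopropenyl group, and the tertiary radical at C27 adds 6-endo to the terminal enone carbon C30.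
- Merits: the quaternary carbon is made under neutral, mild conditions by a reaction little affected by crowding, and it tolerates more functionality than a potassium alkoxide.
- Weak points: A3 already holds four contiguous stereocentres (C2, C5, C6, C7) that must be set first. The cis fusion is inherited, not made, and in A4 it sits next to the C32 ketone, where C5 can epimerise. The C32 carbinol then needs a methyl addition whose facial outcome on a flexible cis-decalone is open. The radical can also be reduced before it cyclises.
- Comparison: the ring-forming step itself is milder and probably more robust than the anionic oxy-Cope shift. The chosen plan sets against it that C5, C6 and C32 arise in fixed relation from a flat phenol by one cycloaddition and one rearrangement, with C32 settled before ring D exists.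

**Alternative 3:** The cut is in ring A: C14–C15 and C15–C17 are unmade, so bromo-oxepene ketal A6 goes back to bicyclic dihydropyran A5 by removal of one carbon. Forward, dibromocarbene (CHBr3, KOtBu) adds to the C14=C17 enol ether, and AgBF4 in methanol opens the dibromocyclopropane to the ring-expanded bromoallyl cation, trapped at C17.
- Merits: every operation is classical, the expansion is strain-driven, and the vinyl bromide marks C15.
- Weak points: carbene generation with KOtBu must coexist with the enolisable C24 ketone and the ester of A5. A6 is still far from ring A: C17 needs its second methyl by substitution at a tertiary allylic ketal carbon, where allylic transposition competes; the vinyl bromide must become the C15 ketone; and the C24 ketone needs the indirect methylenation, epoxidation and reduction route, because methyl nucleophiles enter equatorially and give the wrong epimer. The east half is not addressed.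
- Comparison: it avoids the one unprecedented step of the chosen route (step 18) and is the safer road in that respect. The chosen plan sets against it a west bicycle with all four stereocentres three steps from farnesol, and a key step aimed at the harder half.

Key step: step 8

Remark 1: compounds 2 and 4–7 are racemic; each is drawn as the enantiomer that leads to 33, and single-enantiomer material starts with 8.
Remark 2: Grignard reagent 9, (−)-menthyl chloromethyl ether and the L-configured Shi ketone (1,2:4,5-di-O-isopropylidene-β-L-erythro-2,3-hexodiulo-2,6-pyranose, from L-sorbose) are assumed to be purchasable.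

## Steps

Step 1
Reactants: 1 2,6-dimethylphenol
Product: 2 rac-6-acetoxy-2,6-dimethylcyclohexa-2,4-dien-1-one
Conditions: Pb(OAc)4, AcOH/CH2Cl2, 0 °C to rt
Reagents that add atoms: lead tetraacetate, CC(=O)O[Pb](OC(C)=O)(OC(C)=O)OC(C)=O
Why: Wessely acetoxylation: the aryloxy–lead intermediate delivers acetate to a methyl-bearing ortho carbon (both are equivalent), and the acetate, unlike the free o-quinol, does not dimerise readily. C32 is formed racemic.

Step 2
Reactants: 2 rac-6-acetoxy-2,6-dimethylcyclohexa-2,4-dien-1-one; 3 (E)-1,2-bis(phenylsulfonyl)ethene
Product: 4 rac-3-acetoxy-1,3-dimethyl-7,8-bis(phenylsulfonyl)bicyclo[2.2.2]oct-5-en-2-one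
Conditions: toluene, 100 °C
Reagents that add atoms: none
Why: Diels–Alder reaction with 3 as an acetylene equivalent. o-Quinol acetates take up dienophiles on the face that carries the acetoxy group, so the C32 oxygen ends syn to the new C6–C7 bridge and the C32 methyl syn to the C3=C4 bridge; C2 and C5 follow from this face. The trans-disulfone is formed in both orientations, which is of no consequence.

Step 3
Reactants: 4 rac-3-acetoxy-1,3-dimethyl-7,8-bis(phenylsulfonyl)bicyclo[2.2.2]oct-5-en-2-one
Product: 5 rac-3-acetoxy-1,3-dimethyl-5,6-bis(phenylsulfonyl)bicyclo[2.2.2]octan-2-one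
Conditions: H2 (1 atm), Pd/C, EtOAc, rt
Reagents that add atoms: none
Why: Catalytic hydrogenation of the only C=C bond turns the diene-derived bridge into the C3–C4 ethano bridge; sulfones, ketone and acetate are inert.

Step 4
Reactants: 5 rac-3-acetoxy-1,3-dimethyl-5,6-bis(phenylsulfonyl)bicyclo[2.2.2]octan-2-one
Product: 6 rac-3-acetoxy-1,3-dimethylbicyclo[2.2.2]oct-5-en-2-one
Conditions: 6% Na(Hg), NaH2PO4, MeOH/THF, −20 °C
Reagents that add atoms: none
Why: Reductive elimination of the vicinal disulfone (two-electron loss of two sulfinate ions) unmasks the C6=C7 bridge on the oxygen-bearing side of C32. Buffer, low temperature and short contact are chosen to spare the α-acetoxy ketone.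

Step 5
Reactants: 6 rac-3-acetoxy-1,3-dimethylbicyclo[2.2.2]oct-5-en-2-one
Product: 7 rac-3-hydroxy-1,3-dimethylbicyclo[2.2.2]oct-5-en-2-one
Conditions: K2CO3, MeOH, 0 °C
Reagents that add atoms: none
Why: Transesterification of an activated α-acyloxy ketone ester; the mild carbonate at 0 °C should avoid α-ketol rearrangement of the bicyclic ketol.

Step 6
Reactants: 7 rac-3-hydroxy-1,3-dimethylbicyclo[2.2.2]oct-5-en-2-one
Product: 8 (1R,3R,4S)-3-{[(1R,2S,5R)-menthyloxy]methoxy}-1,3-dimethylbicyclo[2.2.2]oct-5-en-2-one
Conditions: (−)-menthyl chloromethyl ether, i-Pr2NEt, Bu4NI (cat.), CH2Cl2, 40 °C; chromatographic separation of the two diastereomers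
Reagents that add atoms: (1R,2S,5R)-(−)-menthyl chloromethyl ether, ClCO[C@@H]1C[C@H](C)CC[C@H]1C(C)C
Why: Alkylation of the tertiary alcohol with a chloromethyl ether (formaldehyde acetal protection). The chiral acetal turns the racemate into two diastereomers, so separation is a resolution by diastereomer formation, and the acetal cannot migrate to a neighbouring alkoxide as a silyl group could. The configuration of the diastereomer taken on must be proved, for example by X-ray analysis of 8 or 10.

Step 7
Reactants: 8 (1R,3R,4S)-3-{[(1R,2S,5R)-menthyloxy]methoxy}-1,3-dimethylbicyclo[2.2.2]oct-5-en-2-one; 9 2-methylprop-1-enylmagnesium bromide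
Product: 10 (1R,2R,3R,4S)-3-{[(1R,2S,5R)-menthyloxy]methoxy}-1,3-dimethyl-2-(2-methylprop-1-enyl)bicyclo[2.2.2]oct-5-en-2-ol
Conditions: 9, CeCl3, THF, −78 °C; then 8, −78 to 0 °C
Reagents that add atoms: none
Why: Organocerium 1,2-addition to a hindered ketone. Bicyclo[2.2.2]oct-5-en-2-ones are attacked from the side of the etheno bridge, which places the alkenyl group syn to C6=C7 and the hydroxyl syn to the ethano bridge. The C31 centre is lost again in step 8.

Step 8
Reactants: 10 (1R,2R,3R,4S)-3-{[(1R,2S,5R)-menthyloxy]methoxy}-1,3-dimethyl-2-(2-methylprop-1-enyl)bicyclo[2.2.2]oct-5-en-2-ol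
Product: 13 cis-octalone with C31 ketone and C2=C7 alkene, via potassium alkoxide 11 (not isolated), via potassium enolate 12 (not isolated)
Conditions: KH, 18-crown-6, THF, 0 to 50 °C; aq. NH4Cl
Reagents that add atoms: potassium hydride, [K+].[H-] (the potassium of 11 and 12; nothing but hydrogen is added to 13)
Why: Deprotonation of the C31 hydroxyl gives alkoxide 11, whose crown-separated oxyanion weakens the adjacent C2–C31 bond and triggers a [3,3] sigmatropic shift across C27=C30–C31–C2–C7=C6. The closest known reaction type is the anionic oxy-Cope rearrangement of 2-vinylbicyclo[2.2.2]oct-5-en-2-ols to cis-fused octalones. Ring D (C5, C6, C27, C30, C31, C32) closes by formation of the C6–C27 bond inside the six-centre array, held as a boat by the bicycle, while the temporary C2–C31 bond breaks; this is a pericyclic closure, suprafacial on both allyl units, not a polar exo or endo cyclisation. The only new stereocentre, C6, is set by the bicycle: C27 can reach C6 only on the face of the etheno bridge turned toward C31, so H6 ends cis to H5, and C32 keeps the configuration fixed in steps 2 and 6 with its oxygen cis to H5. The step needs the alkenyl group syn to the etheno bridge (secured in step 7) and an O34 group that stays in place (the acetal). It must also outrun cleavage of 11 back to 8 and an alkenyl anion; formation of the conjugated, strain-free enolate 12 makes the shift irreversible, and protonation at C30 gives 13.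

Step 9
Reactants: 13 cis-octalone with C31 ketone and C2=C7 alkene
Product: 14 C31 alcohol (both epimers)
Conditions: LiAlH4, Et2O, 0 °C to rt
Reagents that add atoms: none
Why: Hydride reduction of the hindered ketone; either C31 epimer serves, since the centre is removed in step 11.

Step 10
Reactants: 14 C31 alcohol (both epimers)
Product: 15 C31 S-methyl xanthate
Conditions: NaH, imidazole (cat.), CS2, THF, 0 °C to rt; then MeI
Reagents that add atoms: carbon disulfide, S=C=S; iodomethane, CI
Why: Xanthate formation, the first half of a Barton–McCombie deoxygenation; the sodium alkoxide of a neopentylic secondary alcohol adds to CS2 and is S-methylated.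

Step 11
Reactants: 15 C31 S-methyl xanthate
Product: 16 cis-octalin with C2=C7 alkene and C32 acetal
Conditions: Bu3SnH, AIBN (cat.), toluene, 100 °C
Reagents that add atoms: none
Why: Barton–McCombie radical deoxygenation. A secondary radical does not expel a β-alkoxy group, so O34 survives where a Wolff–Kishner reduction would eliminate it. A high tin hydride concentration should outrun transannular addition of the C31 radical to C7.

Step 12
Reactants: 16 cis-octalin with C2=C7 alkene and C32 acetal
Product: 18 C7 alcohol, via alkylborane 17 (not isolated)
Conditions: BH3·THF, THF, 0 °C to rt; then NaOH aq., H2O2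
Reagents that add atoms: borane–tetrahydrofuran, [BH3-][O+]1CCCC1 (boron of 17); hydrogen peroxide, OO (oxygen on C7)
Why: Hydroboration–oxidation with boron on the less substituted C7. Syn addition from the open face of the cis-octalin (the face of H5 and H6, away from ring D and the C27 methyls) puts H on C2 cis to H6, which sets C2 with its methyl on the ring D side. The C7 carbinol centre is removed in step 13.

Step 13
Reactants: 18 C7 alcohol
Product: 19 C7 ketone
Conditions: Dess–Martin periodinane, NaHCO3, CH2Cl2, 0 °C to rt
Reagents that add atoms: none
Why: Dess–Martin oxidation under buffered, non-enolising conditions keeps C2 and C6 intact.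

Step 14
Reactants: 19 C7 ketone
Product: 20 (E)-C7 bromomethylene compound
Conditions: Ph3P(CH2Br)Br, NaN(SiMe3)2, THF, −78 °C; then 19, −78 °C to rt
Reagents that add atoms: (bromomethyl)triphenylphosphonium bromide, BrC[P+](c1ccccc1)(c1ccccc1)c1ccccc1.[Br-]
Why: Wittig bromomethylenation with the preformed bromo ylide, a reaction known for hindered ring-fusion ketones next to a quaternary carbon. Bromine should end anti to the more hindered α-carbon C6 (which bears C27), i.e. E. Adding the ketone to preformed ylide at low temperature limits enolisation.

Step 15
Reactants: 20 (E)-C7 bromomethylene compound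
Product: 21 (E)-bromoalkene with free C32 hydroxyl
Conditions: HCl (cat.), MeOH, 40 °C
Reagents that add atoms: none
Why: Acid methanolysis of the formaldehyde acetal. The electron-poor bromoalkene is not protonated, which is why the acetal is removed here and not on the final alkene.

Step 16
Reactants: 22 (2E,6E)-farnesol
Product: 23 (2E,6E)-farnesyl tert-butyl carbonate
Conditions: n-BuLi, THF, −78 °C; Boc2O, −78 to 0 °C
Reagents that add atoms: di-tert-butyl dicarbonate, CC(C)(C)OC(=O)OC(=O)OC(C)(C)C
Why: Acylation of the lithium alkoxide with Boc2O, the standard route to allylic tert-butyl carbonates.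

Step 17
Reactants: 23 (2E,6E)-farnesyl tert-butyl carbonate
Product: 24 (6S,7S,10S)-6,7:10,11-diepoxyfarnesyl tert-butyl carbonate
Conditions: L-configured Shi ketone, Oxone, K2CO3, Bu4NHSO4, Na2B4O7/Na2EDTA buffer, MeCN/CH2(OMe)2/H2O, 0 °C
Reagents that add atoms: potassium peroxymonosulfate (the oxidant of Oxone), [K+].[O-]S(=O)(=O)OO
Why: Shi epoxidation through the chiral dioxirane. The two electron-rich trisubstituted alkenes react, while the C10=C24 alkene, deactivated by the allylic carbonate, is spared. The L-configured ketone should give the S,S/S series by the spiro transition-state model, which sets C11 and C21 (and C15, lost in step 24).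

Step 18
Reactants: 24 (6S,7S,10S)-6,7:10,11-diepoxyfarnesyl tert-butyl carbonate
Product: 25 tricyclic hydroxy carbonate
Conditions: BF3·OEt2, CH2Cl2, −78 to −40 °C; aq. NaHCO3
Reagents that add atoms: none
Why: Proposed new method: BF3 opens the terminal epoxide at tertiary C17 with the inner epoxide oxygen O20 as nucleophile (oxepane by 7-endo attack); the epoxonium ion opens at tertiary C11; the C10=C24 alkene attacks C11 anti to O20 through a chair (cyclohexane, 6-endo with respect to the alkene); and the carbonyl oxygen of the tert-butyl carbonate captures the C24 cation, closing a six-membered cyclic carbonate with loss of 2-methylpropene. The closest known reaction types are the endo-selective Lewis acid cascades of 1,5-diepoxides to trans-fused oxepanes ended by alkenes or tert-butyl carbonates, the cation–olefin cyclisation of epoxyfarnesyl esters and the halocarbonate cyclisation of allylic tert-butyl carbonates; new is the allylic-carbonate alkene as relay. C21 is retained, C11 is inverted, and C10 and C24 follow from anti addition across the E alkene.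

Step 19
Reactants: 25 tricyclic hydroxy carbonate
Product: 26 west triol
Conditions: K2CO3, MeOH, 40 °C
Reagents that add atoms: none
Why: Methanolysis of the cyclic carbonate frees O on C9 and O26 without touching a stereocentre.

Step 20
Reactants: 26 west triol
Product: 27 C9 iodide diol
Conditions: I2, PPh3, imidazole, CH2Cl2, 0 °C
Reagents that add atoms: iodine, II
Why: Appel-type iodination, selective for the primary alcohol; the neopentylic secondary C15 hydroxyl and the tertiary C24 hydroxyl are too hindered to compete at 0 °C.

Step 21
Reactants: 27 C9 iodide diol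
Product: 28 C9 iodide bis(triethylsilyl) ether
Conditions: Et3SiOTf, 2,6-lutidine, CH2Cl2, −78 to 0 °C
Reagents that add atoms: triethylsilyl trifluoromethanesulfonate, CC[Si](CC)(CC)OS(=O)(=O)C(F)(F)F
Why: The silyl triflate protects both hindered hydroxyl groups, which is needed for the iodine–lithium exchange of step 22.

Step 22
Reactants: 28 C9 iodide bis(triethylsilyl) ether; 21 (E)-bromoalkene with free C32 hydroxyl
Product: 31 coupled bis(triethylsilyl) ether, via alkyllithium 29 (not isolated), via lithium borinate 30 (not isolated)
Conditions: 28, t-BuLi, Et2O, −78 °C; B-methoxy-9-BBN, THF, −78 °C to rt; then 21, Pd(dppf)Cl2, AsPh3, Cs2CO3, DMF/H2O, rt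
Reagents that add atoms: tert-butyllithium, [Li]C(C)(C)C (lithium of 29); B-methoxy-9-borabicyclo[3.3.1]nonane, COB1C2CCCC1CCC2 (borinate of 30); nothing beyond 28 and 21 remains in 31
Why: Iodine–lithium exchange, capture as the borinate and B-alkyl Suzuki–Miyaura coupling, the standard way to join a primary alkyl iodide to an alkenyl halide. Coupling is stereoretentive at the bromoalkene, so C9 ends on the C2 side, and C10 is not touched. Exchange and borylation at −78 °C keep the γ-silyloxy alkyllithium from silyl migration, and the aqueous base tolerates the free C32 hydroxyl.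

Step 23
Reactants: 31 coupled bis(triethylsilyl) ether
Product: 32 triol (C15, C24, C32 hydroxyl)
Conditions: Bu4NF, THF, rt to 40 °C
Reagents that add atoms: none
Why: Fluoride desilylation under near-neutral conditions that leave the alkene and the tertiary alcohols alone.

Step 24
Reactants: 32 triol (C15, C24, C32 hydroxyl)
Product: 33 target compound CNP0232921.1
Conditions: Dess–Martin periodinane, NaHCO3, CH2Cl2, rt
Reagents that add atoms: none
Why: Dess–Martin oxidation of the only secondary alcohol gives the C15 ketone; tertiary alcohols and the trisubstituted alkene do not react, and the C15 centre set in step 17 disappears.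

## Compound list

1 | 2,6-dimethylphenol | Cc1cccc(C)c1O | starting material
2 | rac-6-acetoxy-2,6-dimethylcyclohexa-2,4-dien-1-one (6R enantiomer drawn) | CC(=O)O[C@]1(C)C=CC=C(C)C1=O | intermediate
3 | (E)-1,2-bis(phenylsulfonyl)ethene | O=S(=O)(/C=C/S(=O)(=O)c1ccccc1)c1ccccc1 | starting material
4 | rac-3-acetoxy-1,3-dimethyl-7,8-bis(phenylsulfonyl)bicyclo[2.2.2]oct-5-en-2-one (acetoxy toward the C7–C8 bridge; sulfonyl groups trans, both orientations) | C[C@@]12C=C[C@@H](C(S(=O)(=O)c3ccccc3)C1S(=O)(=O)c1ccccc1)[C@@](C)(OC(C)=O)C2=O | intermediate
5 | rac-3-acetoxy-1,3-dimethyl-5,6-bis(phenylsulfonyl)bicyclo[2.2.2]octan-2-one (acetoxy toward the disulfonyl bridge) | C[C@@]12CC[C@@H](C(S(=O)(=O)c3ccccc3)C1S(=O)(=O)c1ccccc1)[C@@](C)(OC(C)=O)C2=O | intermediate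
6 | rac-3-acetoxy-1,3-dimethylbicyclo[2.2.2]oct-5-en-2-one (acetoxy syn to C5=C6) | C[C@@]12CC[C@@H](C=C1)[C@@](C)(OC(C)=O)C2=O | intermediate
7 | rac-3-hydroxy-1,3-dimethylbicyclo[2.2.2]oct-5-en-2-one (hydroxyl syn to C5=C6) | C[C@@]12CC[C@@H](C=C1)[C@@](C)(O)C2=O | intermediate
8 | (1R,3R,4S)-3-{[(1R,2S,5R)-menthyloxy]methoxy}-1,3-dimethylbicyclo[2.2.2]oct-5-en-2-one | C[C@@]12CC[C@@H](C=C1)[C@@](C)(OCO[C@@H]3C[C@H](C)CC[C@H]3C(C)C)C2=O | intermediate
9 | 2-methylprop-1-enylmagnesium bromide | CC(C)=C[Mg]Br | starting material
10 | (1R,2R,3R,4S)-3-{[(1R,2S,5R)-menthyloxy]methoxy}-1,3-dimethyl-2-(2-methylprop-1-enyl)bicyclo[2.2.2]oct-5-en-2-ol (hydroxyl syn to the ethano bridge; alkenyl group and C3 oxygen syn to the etheno bridge) | C[C@@]12CC[C@@H](C=C1)[C@@](C)(OCO[C@@H]3C[C@H](C)CC[C@H]3C(C)C)[C@@]2(O)C=C(C)C | intermediate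
11 | potassium alkoxide of 10 | C[C@@]12CC[C@@H](C=C1)[C@@](C)(OCO[C@@H]3C[C@H](C)CC[C@H]3C(C)C)[C@@]2([O-])C=C(C)C.[K+] | intermediate (not isolated)
12 | potassium C30=C31 enolate of 13 | CC1=C[C@H]2C(C)(C)C=C([O-])[C@](C)(OCO[C@@H]3C[C@H](C)CC[C@H]3C(C)C)[C@H]2CC1.[K+] | intermediate (not isolated)
13 | cis-octalone: ring C with C2=C7 alkene (methyl on C2), ring D with gem-dimethyl C27, C31 ketone and C32 methyl/(menthyloxy)methoxy; H5, H6 and O34 on one face | CC1=C[C@H]2C(C)(C)CC(=O)[C@](C)(OCO[C@@H]3C[C@H](C)CC[C@H]3C(C)C)[C@H]2CC1 | intermediate
14 | C31 alcohol of 13 (both C31 epimers) | CC1=C[C@H]2C(C)(C)CC(O)[C@](C)(OCO[C@@H]3C[C@H](C)CC[C@H]3C(C)C)[C@H]2CC1 | intermediate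
15 | O-(C31) S-methyl xanthate of 14 | CC1=C[C@H]2C(C)(C)CC(OC(=S)SC)[C@](C)(OCO[C@@H]3C[C@H](C)CC[C@H]3C(C)C)[C@H]2CC1 | intermediate
16 | cis-octalin: C2=C7 alkene, C27 gem-dimethyl, C32 methyl/(menthyloxy)methoxy, C30 and C31 methylene | CC1=C[C@H]2C(C)(C)CC[C@](C)(OCO[C@@H]3C[C@H](C)CC[C@H]3C(C)C)[C@H]2CC1 | intermediate
17 | C7 alkylborane (BH2 on C7 and H on C2, both cis to H6) | C[C@@H]1CC[C@H]2[C@@H]([C@H]1B)C(C)(C)CC[C@]2(C)OCO[C@@H]3C[C@H](C)CC[C@H]3C(C)C | intermediate (not isolated)
18 | cis-decalin C7 alcohol (hydroxyl cis to H6; C2 methyl on the ring D face) | C[C@@H]1CC[C@H]2[C@@H]([C@H]1O)C(C)(C)CC[C@]2(C)OCO[C@@H]3C[C@H](C)CC[C@H]3C(C)C | intermediate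
19 | cis-decalin C7 ketone (C2, C5, C6, C32 as in 33; O34 as menthyloxymethyl ether) | C[C@@H]1CC[C@H]2[C@@H](C1=O)C(C)(C)CC[C@]2(C)OCO[C@@H]3C[C@H](C)CC[C@H]3C(C)C | intermediate
20 | (E)-C7 bromomethylene compound (Br trans to C6), O34 as menthyloxymethyl ether | C[C@@H]1CC[C@H]2[C@@H](/C1=C/Br)C(C)(C)CC[C@]2(C)OCO[C@@H]3C[C@H](C)CC[C@H]3C(C)C | intermediate
21 | (E)-bromoalkene with free C32 hydroxyl (east coupling partner) | C[C@@H]1CC[C@H]2[C@@H](/C1=C/Br)C(C)(C)CC[C@]2(C)O | intermediate
22 | (2E,6E)-farnesol | CC(C)=CCC/C(C)=C/CC/C(C)=C/CO | starting material
23 | (2E,6E)-farnesyl tert-butyl carbonate | CC(C)=CCC/C(C)=C/CC/C(C)=C/COC(=O)OC(C)(C)C | intermediate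
24 | (2E,6S,7S,10S)-6,7:10,11-diepoxyfarnesyl tert-butyl carbonate | CC1(C)O[C@H]1CC[C@]2(C)O[C@H]2CC/C(C)=C/COC(=O)OC(C)(C)C | intermediate
25 | tricyclic hydroxy carbonate: trans-fused oxepane–cyclohexane with a six-membered cyclic carbonate joining O on C9 and O26; 15S hydroxyl; C10, C11, C21, C24 as in 33 | O=C1OC[C@H]2[C@]3(C)CC[C@H](O)C(C)(C)O[C@H]3CC[C@]2(C)O1 | intermediate
26 | west triol (C9 primary, C15 secondary, C24 tertiary hydroxyl) | OC[C@H]1[C@]2(C)CC[C@H](O)C(C)(C)O[C@H]2CC[C@]1(C)O | intermediate
27 | C9 iodide diol | IC[C@H]1[C@]2(C)CC[C@H](O)C(C)(C)O[C@H]2CC[C@]1(C)O | intermediate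
28 | C9 iodide with O on C15 and O26 as triethylsilyl ethers (west coupling partner) | IC[C@H]1[C@]2(C)CC[C@H](O[Si](CC)(CC)CC)C(C)(C)O[C@H]2CC[C@]1(C)O[Si](CC)(CC)CC | intermediate
29 | C9 alkyllithium from 28 | [Li]C[C@H]1[C@]2(C)CC[C@H](O[Si](CC)(CC)CC)C(C)(C)O[C@H]2CC[C@]1(C)O[Si](CC)(CC)CC | intermediate (not isolated)
30 | lithium B-alkyl-B-methoxy-9-borabicyclo[3.3.1]nonane borinate (alkyl = C9 of the west half) | CO[B-]1(C[C@H]2[C@]3(C)CC[C@H](O[Si](CC)(CC)CC)C(C)(C)O[C@H]3CC[C@]2(C)O[Si](CC)(CC)CC)C4CCCC1CCC4.[Li+] | intermediate (not isolated)
31 | coupled product: skeleton of 33 with O on C15 and O26 as triethylsilyl ethers, free C32 hydroxyl | C[C@@H]1CC[C@H]2[C@@H](/C1=C/C[C@H]1[C@]3(C)CC[C@H](O[Si](CC)(CC)CC)C(C)(C)O[C@H]3CC[C@]1(C)O[Si](CC)(CC)CC)C(C)(C)CC[C@]2(C)O | intermediate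
32 | triol: 33 with a 15S hydroxyl in place of the C15 ketone | C[C@@H]1CC[C@H]2[C@@H](/C1=C/C[C@H]1[C@]3(C)CC[C@H](O)C(C)(C)O[C@H]3CC[C@]1(C)O)C(C)(C)CC[C@]2(C)O | intermediate
33 | CNP0232921.1 (7E; 2R, 5S, 6R, 10S, 11S, 21S, 24S, 32S in SMILES-order numbering) | C[C@@H]1CC[C@H]2[C@@H](/C1=C/C[C@H]1[C@]3(C)CCC(=O)C(C)(C)O[C@H]3CC[C@]1(C)O)C(C)(C)CC[C@]2(C)O | target

## Step count and least certain steps

Total: 24 steps. Longest linear sequence: 18 steps (steps 1–15 and 22–24); the west branch (steps 16–21) joins at step 22.

**Step 18 (proposed new method).** The allylic-carbonate alkene is a weakened π-nucleophile, so the cascade may stop early (elimination or fluoride capture at C11), may run in the wrong direction if the inner epoxide is activated first (tetrahydrofuran formation), or may end by proton loss at C24 instead of carbonate capture.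
- Fallback, by known chemistry, from 22 back to 26: acetylation gives farnesyl acetate F1, and Shi epoxidation gives diepoxy acetate F2. A Me3SiOTf/2,6-di-tert-butyl-4-methylpyridine cascade ended by proton loss from C25, followed by desilylation, gives exocyclic alkene F3. Peracid epoxidation on the face away from the axial C12 methyl gives spiro-epoxide F4, and LiAlH4 opens the epoxide at its methylene carbon and removes the acetate to give 26.

**Step 8 (key step).** Bond formation to the fully substituted alkene terminus, with one methyl forced into the boat, may make the shift slow, so that fragmentation of alkoxide 11 back to 8 or decomposition at higher temperature takes over.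
- Fallback, from 8 back to 13: the quaternary centre is built in two stages. (E)-Prop-1-enylmagnesium bromide/CeCl3 gives propenyl carbinol F5, whose anionic oxy-Cope shift gives monomethyl octalone F6. Saegusa–Ito dehydrogenation (LiN(i-Pr)2, Me3SiCl; Pd(OAc)2) gives enone F7, and conjugate addition of Me2CuLi with Me3SiCl gives 13.

**Step 4.** The amalgam may also cleave the α-acetoxy group (over-reduction of the α-acyloxy ketone).
- Fallback, from 5 back to 7: the reduction is deliberately run to the deoxygenated ketone 1,3-dimethylbicyclo[2.2.2]oct-5-en-2-one F8 with excess amalgam or SmI2. Its potassium enolate (KN(SiMe3)2) is then hydroxylated with 3-phenyl-2-(phenylsulfonyl)oxaziridine from the less hindered etheno face, which gives 7 with the same C32 configuration.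

**Step 6.** The menthyl unit is remote from the bicycle, so the two diastereomeric acetals may not separate.
- Fallback, from 7 back to 8: the enantiomers of 7 are separated by preparative chromatography on a chiral stationary phase, and the required enantiomer is protected as in step 6. No new compound arises.

**Step 14.** The ylide may enolise the hindered ketone instead of adding, with recovered or C2/C6-epimerised ketone as the result, and the E preference may erode because C2 also carries a substituent.
- Fallback, from 19 back to 31: non-basic Ramirez dibromomethylenation (CBr4, PPh3) gives dibromoalkene F9, and acid methanolysis gives dibromoalkene alcohol F10. Site-selective Suzuki–Miyaura coupling of the less hindered bromide (on the C2 side) with borinate 30 gives bromodiene F11, and palladium-catalysed hydrodebromination with Bu3SnH gives 31.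

## Further compounds

F1 | step 18 | (2E,6E)-farnesyl acetate | CC(C)=CCC/C(C)=C/CC/C(C)=C/COC(C)=O
F2 | step 18 | (2E,6S,7S,10S)-6,7:10,11-diepoxyfarnesyl acetate | CC1(C)O[C@H]1CC[C@]2(C)O[C@H]2CC/C(C)=C/COC(C)=O
F3 | step 18 | bicyclic exocyclic alkene: trans-fused oxepane–cyclohexane with C24=C25 methylene, C9 acetate and C15 hydroxyl | CC(=O)OC[C@H]1[C@]2(C)CC[C@H](O)C(C)(C)O[C@H]2CCC1=C
F4 | step 18 | C24 spiro-epoxide of F3 (epoxide oxygen anti to the C12 methyl) | CC(=O)OC[C@H]1[C@]2(C)CC[C@H](O)C(C)(C)O[C@H]2CC[C@@]13CO3
F5 | step 8 | (E)-prop-1-enyl analogue of 10 | C[C@@]12CC[C@@H](C=C1)[C@@](C)(OCO[C@@H]3C[C@H](C)CC[C@H]3C(C)C)[C@@]2(O)/C=C/C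
F6 | step 8 | analogue of 13 with one methyl on C27 (either C27 epimer) | CC1=C[C@H]2C(C)CC(=O)[C@](C)(OCO[C@@H]3C[C@H](C)CC[C@H]3C(C)C)[C@H]2CC1
F7 | step 8 | C27=C30 enone from F6 | CC1=C[C@H]2C(C)=CC(=O)[C@](C)(OCO[C@@H]3C[C@H](C)CC[C@H]3C(C)C)[C@H]2CC1
F8 | step 4 | rac-1,3-dimethylbicyclo[2.2.2]oct-5-en-2-one (C3 epimers) | C[C@@]12CC[C@@H](C=C1)C(C)C2=O
F0 | step 6 | none | none
F9 | step 14 | C7 dibromomethylene analogue of 20 | C[C@@H]1CC[C@H]2[C@@H](C1=C(Br)Br)C(C)(C)CC[C@]2(C)OCO[C@@H]3C[C@H](C)CC[C@H]3C(C)C
F10 | step 14 | C7 dibromomethylene analogue of 21 | C[C@@H]1CC[C@H]2[C@@H](C1=C(Br)Br)C(C)(C)CC[C@]2(C)O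
F11 | step 14 | 8-bromo analogue of 31 (Br cis to C6, C9 cis to C2) | C[C@@H]1CC[C@H]2[C@@H](/C1=C(Br)/C[C@H]1[C@]3(C)CC[C@H](O[Si](CC)(CC)CC)C(C)(C)O[C@H]3CC[C@]1(C)O[Si](CC)(CC)CC)C(C)(C)CC[C@]2(C)O
A1 | alternative 1 | tert-butyl (3E,7S,8S,11S)-7,8:11,12-diepoxyhomofarnesoate | CC1(C)O[C@H]1CC[C@]2(C)O[C@H]2CC/C(C)=C/CC(=O)OC(C)(C)C
A2 | alternative 1 | tricyclic C15-hydroxy oxepane γ-lactone | O=C4C[C@H]1[C@]3(C)CC[C@H](O)C(C)(C)O[C@H]3CC[C@]1(C)O4
A3 | alternative 2 | cyclohexane with C5 acryloyl, C6 isopropenyl, C7 tert-butyldimethylsilyl ether and C2 methyl | C[C@@H]1CC[C@H](C(=O)C=C)[C@@H]([C@H]1O[Si](C)(C)C(C)(C)C)C(C)=C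
A4 | alternative 2 | cis-fused decalone with C32 ketone, C27 gem-dimethyl and C7 silyl ether | C[C@@H]1CC[C@H]2[C@@H]([C@H]1O[Si](C)(C)C(C)(C)C)C(C)(C)CCC2=O
A5 | alternative 3 | bicyclic dihydropyran (C14=C17 enol ether) with C24 ketone and C10 CH2CO2Me | COC(=O)C[C@H]1[C@]2(C)CC=C(C)O[C@H]2CCC1=O
A6 | alternative 3 | ring-expanded bromo-oxepene methyl ketal | COC(=O)C[C@H]1[C@]2(C)CC=C(Br)[C@@](C)(OC)O[C@H]2CCC1=O
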